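**Target:** (13R)-3α,20-diacetoxy-7α,13-dihydroxy-9βH-labda-8(17),14-dien-2α-yl angelate (H-5 α, CH2OAc on C10 β, side chain on C9 α, i.e. a 9-epi-labdane). This matches the given SMILES centre by centre.

**Retrosynthetic overview**
1. Target ⇐ allylic hydroxylation at C7 and inversion/acetylation at C3 of a bicyclic 2α-angeloyloxy-3β-ol.
2. Key disconnection: the C4–C5 and C9–C10 bonds, formed in one radical cascade from an acyclic (Z,Z)-epoxy triene ester. Ring A closes first, ring B second, and the 8(17)-olefin forms in the terminating step.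
3. Acyclic chain ⇐ Z-selective Wittig union at C5=C10 of a C5–C16 ylide and a C20/C10/C1–C4 α-silyloxy ketone.
4. Ylide fragment: carbocupration of propyne (Z-C8=C9), conjugate addition to methyl vinyl ketone, C13 by asymmetric epoxidation and ylide homologation. Ketone fragment: asymmetric aldol of silyloxyacetone with prenal, then hydroxyl-directed epoxidation.

**Assumptions:** The silyl ethers 1 and 13 are bought as such. Labdane numbering (C1–C20) is used for all atoms, including in the acyclic precursors. If the chiral catalyst of step 2 or the chiral borane of step 5 shows the opposite facial sense to that stated, its antipode is used.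

Step 1
Reactants: 1 (3-bromopropoxy)(tert-butyl)dimethylsilane; 2 propyne; 3 but-3-en-2-one
Product: 7 (5Z)-9-(tert-butyldimethylsilyloxy)-6-methylnon-5-en-2-one, via Grignard reagent 4 (not isolated), via alkenylcopper 5 (not isolated), via silyl enol ether 6 (not isolated)
Conditions: Mg, THF; CuBr·SMe2, Et2O/Me2S, −45 °C; propyne, −25 °C; Me3SiCl, but-3-en-2-one, −78 → −20 °C; NH4Cl (aq), then citric acid (aq)
Reagents that add atoms: none
Why: Normant carbocupration, in which the alkylcopper adds syn across propyne with copper on the terminal carbon so that C7 and C9–Cu are cis, followed by Me3SiCl-accelerated conjugate addition of the configurationally stable alkenylcopper to the enone, which fixes the Z-C8=C9 olefin.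

Step 2
Reactants: 7 (5Z)-9-(tert-butyldimethylsilyloxy)-6-methylnon-5-en-2-one
Product: 8 tert-butyldimethyl{[(4Z)-4-methyl-7-[(2R)-2-methyloxiran-2-yl]hept-4-en-1-yl]oxy}silane
Conditions: Me3S(O)I, NaH, THF; LaLi3[(R)-binaphthoxide]3 (5 mol%), (2,4,6-(MeO)3C6H2)3P=O (5 mol%), MS 5 Å, 25 °C
Reagents that add atoms: trimethylsulfoxonium iodide, C[S+](C)(C)=O.[I-]
Why: Catalytic asymmetric Corey–Chaykovsky epoxidation of a methyl ketone, in which the chiral lanthanum–lithium binaphthoxide/phosphine oxide catalyst directs the sulfoxonium ylide to one face of the carbonyl and sets C13 as R.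

Step 3
Reactants: 8 tert-butyldimethyl{[(4Z)-4-methyl-7-[(2R)-2-methyloxiran-2-yl]hept-4-en-1-yl]oxy}silane
Product: 10 (3R,6Z)-3,7-dimethyldeca-1,6-diene-3,10-diol, via silyl ether 9 (not isolated)
Conditions: Me3SI, n-BuLi, THF, −10 → 25 °C; then Bu4NF, 25 °C
Reagents that add atoms: trimethylsulfonium iodide, C[S+](C)C.[I-]
Why: One-carbon homologation of a terminal epoxide with dimethylsulfonium methylide (ylide opening at the CH2 carbon, then base-induced loss of Me2S) gives the tertiary vinyl carbinol with C13 untouched, and fluoride then cleaves the silyl ether in the same flask.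

Step 4
Reactants: 10 (3R,6Z)-3,7-dimethyldeca-1,6-diene-3,10-diol
Product: 12 [(4Z,8R)-8-hydroxy-4,8-dimethyldeca-4,9-dien-1-yl]triphenylphosphonium iodide, via iodide 11 (not isolated)
Conditions: I2, PPh3, imidazole, CH2Cl2, 0 °C; then PPh3, MeCN, 80 °C
Reagents that add atoms: iodine, II; triphenylphosphine, c1ccc(cc1)P(c1ccccc1)c1ccccc1
Why: Appel iodination is selective for the primary over the tertiary allylic hydroxyl, and SN2 quaternisation of triphenylphosphine by the primary iodide gives the Wittig salt without touching a stereocentre.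

Step 5
Reactants: 13 1-(tert-butyldimethylsilyloxy)propan-2-one; 14 3-methylbut-2-enal
Product: 17 (4R)-1-(tert-butyldimethylsilyloxy)-4-hydroxy-6-methylhept-5-en-2-one, via boron enolate 15 (not isolated), via boron aldolate 16 (not isolated)
Conditions: (−)-Ipc2BCl, Et3N, Et2O, −78 → 0 °C; 14, −78 → −20 °C; H2O2, MeOH, pH 7 buffer
Reagents that add atoms: none
Why: Paterson boron aldol reaction, in which the bulky borane enolises the ketone on its methyl side and the chiral diisopinocampheylboron enolate adds to the enal through a cyclic six-membered transition state, setting the C2 carbinol as R by reagent control.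

Step 6
Reactants: 17 (4R)-1-(tert-butyldimethylsilyloxy)-4-hydroxy-6-methylhept-5-en-2-one
Product: 18 (4R)-1-(tert-butyldimethylsilyloxy)-4-[(2S)-3,3-dimethyloxiran-2-yl]-4-hydroxybutan-2-one
Conditions: mCPBA, NaHCO3, CH2Cl2, 0 °C
Reagents that add atoms: 3-chloroperoxybenzoic acid, OOC(=O)c1cccc(Cl)c1
Why: Hydroxyl-directed peracid epoxidation of an allylic alcohol, in which minimised 1,3-allylic strain with the cis methyl group gives the threo epoxy alcohol and so sets C3 as S relative to C2.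

Step 7
Reactants: 18 (4R)-1-(tert-butyldimethylsilyloxy)-4-[(2S)-3,3-dimethyloxiran-2-yl]-4-hydroxybutan-2-one
Product: 19 (4R)-1-(tert-butyldimethylsilyloxy)-4-[(2S)-3,3-dimethyloxiran-2-yl]-4-(triethylsilyloxy)butan-2-one
Conditions: Et3SiCl, imidazole, CH2Cl2, 0 °C
Reagents that add atoms: chlorotriethylsilane, CC[Si](Cl)(CC)CC
Why: Silylation masks the β-hydroxyl so that the ketone survives the basic ylide without retro-aldol cleavage.

Step 8
Reactants: 12 [(4Z,8R)-8-hydroxy-4,8-dimethyldeca-4,9-dien-1-yl]triphenylphosphonium iodide; 19 (4R)-1-(tert-butyldimethylsilyloxy)-4-[(2S)-3,3-dimethyloxiran-2-yl]-4-(triethylsilyloxy)butan-2-one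
Product: 21 (2Z,6Z,10R)-1-(tert-butyldimethylsilyloxy)-2-{(2R)-2-[(2S)-3,3-dimethyloxiran-2-yl]-2-(triethylsilyloxy)ethyl}-6,10-dimethyldodeca-2,6,11-trien-10-ol, via ylide 20 (not isolated)
Conditions: 12, KN(SiMe3)2 (2.05 equiv), THF, −78 → 0 °C; 19, −78 → 25 °C
Reagents that add atoms: none
Why: Still's Z-selective Wittig reaction of a non-stabilised ylide with an α-silyloxy ketone places the incoming chain cis to the CH2O group, giving the Z-C5=C10 olefin (C6 cis to C20) that the trans ring fusion requires.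

Step 9
Reactants: 21 (2Z,6Z,10R)-1-(tert-butyldimethylsilyloxy)-2-{(2R)-2-[(2S)-3,3-dimethyloxiran-2-yl]-2-(triethylsilyloxy)ethyl}-6,10-dimethyldodeca-2,6,11-trien-10-ol
Product: 22 (2Z,6Z,10R)-2-{(2R)-2-[(2S)-3,3-dimethyloxiran-2-yl]-2-hydroxyethyl}-6,10-dimethyldodeca-2,6,11-triene-1,10-diol
Conditions: Bu4NF, AcOH, THF, 0 → 25 °C
Reagents that add atoms: none
Why: Acetic-acid-buffered fluoride desilylation removes both silyl ethers while the trisubstituted epoxide and the tertiary allylic alcohol stay intact.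

Step 10
Reactants: 22 (2Z,6Z,10R)-2-{(2R)-2-[(2S)-3,3-dimethyloxiran-2-yl]-2-hydroxyethyl}-6,10-dimethyldodeca-2,6,11-triene-1,10-diol
Product: 23 (2Z,6Z,10R)-2-{(2R)-2-[(2S)-3,3-dimethyloxiran-2-yl]-2-hydroxyethyl}-10-hydroxy-6,10-dimethyldodeca-2,6,11-trien-1-yl acetate
Conditions: Ac2O (1.05 equiv), 2,4,6-collidine, CH2Cl2, −20 °C
Reagents that add atoms: acetic anhydride, CC(=O)OC(C)=O
Why: Kinetic acylation discriminates the primary allylic C20 hydroxyl from the hindered secondary C2 hydroxyl and the tertiary C13 hydroxyl.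

Step 11
Reactants: 23 (2Z,6Z,10R)-2-{(2R)-2-[(2S)-3,3-dimethyloxiran-2-yl]-2-hydroxyethyl}-10-hydroxy-6,10-dimethyldodeca-2,6,11-trien-1-yl acetate; 24 (2Z)-2-methylbut-2-enoic acid (angelic acid)
Product: 26 (2Z,6Z,10R)-2-{(2R)-2-[(2S)-3,3-dimethyloxiran-2-yl]-2-[(2Z)-2-methylbut-2-enoyloxy]ethyl}-10-hydroxy-6,10-dimethyldodeca-2,6,11-trien-1-yl acetate, via mixed anhydride 25 (not isolated)
Conditions: 24, 2,4,6-Cl3C6H2COCl, Et3N, toluene, 25 °C; then 23, 75 °C
Reagents that add atoms: none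
Why: Yamaguchi esterification through the mixed anhydride without DMAP acylates the C2 hydroxyl with retention and without angelate-to-tiglate isomerisation.

Step 12
Reactants: 26 (2Z,6Z,10R)-2-{(2R)-2-[(2S)-3,3-dimethyloxiran-2-yl]-2-[(2Z)-2-methylbut-2-enoyloxy]ethyl}-10-hydroxy-6,10-dimethyldodeca-2,6,11-trien-1-yl acetate
Product: 27 (13R)-20-acetoxy-3β,13-dihydroxy-9βH-labda-8(17),14-dien-2α-yl (2Z)-2-methylbut-2-enoate
Conditions: Cp2TiCl2 (2.5 equiv), Mn dust, THF, 25 °C; slow addition of 26 (0.01 M); then 0.5 M HCl (aq), 0 °C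
Reagents that add atoms: none
Why: Radical bicyclization (Nugent–RajanBabu epoxide opening by Cp2TiCl with a polyene cascade), in which homolysis of the C4–O bond gives the tertiary C4 radical that closes ring A 6-endo onto C5 and then ring B 6-endo onto C9 through chair–chair transition states with the C3 titanoxy and C2 ester groups equatorial, the Z-C5=C10 olefin placing C6 equatorial (H-5 α, C20 β, trans fusion) and the Z-C8=C9 olefin forcing C11 axial (side chain 9α), after which the C8 radical is captured by a second Cp2TiCl and loses a methyl hydrogen by β-hydride elimination to give the 8(17)-olefin.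

Step 13
Reactants: 27 (13R)-20-acetoxy-3β,13-dihydroxy-9βH-labda-8(17),14-dien-2α-yl (2Z)-2-methylbut-2-enoate
Product: 28 (13R)-20-acetoxy-13-hydroxy-3-oxo-9βH-labda-8(17),14-dien-2α-yl (2Z)-2-methylbut-2-enoate
Conditions: Dess–Martin periodinane, NaHCO3, CH2Cl2, 0 → 25 °C
Reagents that add atoms: none
Why: Dess–Martin oxidation of the secondary 3β-alcohol erases the C3 centre while the tertiary carbinol, the olefins and the esters are inert.

Step 14
Reactants: 28 (13R)-20-acetoxy-13-hydroxy-3-oxo-9βH-labda-8(17),14-dien-2α-yl (2Z)-2-methylbut-2-enoate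
Product: 30 (13R)-3α,20-diacetoxy-13-hydroxy-9βH-labda-8(17),14-dien-2α-yl (2Z)-2-methylbut-2-enoate, via lithium alkoxide 29 (not isolated)
Conditions: LiBH(s-Bu)3, THF, −78 °C; then Ac2O, −78 → 0 °C
Reagents that add atoms: acetic anhydride, CC(=O)OC(C)=O
Why: Substrate-controlled ketone reduction, in which the bulky trialkylborohydride avoids the axial α trajectory (1,3-diaxial to H-1α and H-5α) and attacks C3 from the equatorial β side to give the axial 3α-alkoxide, which is acetylated in the flask before the neighbouring angelate can migrate.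

Step 15
Reactants: 30 (13R)-3α,20-diacetoxy-13-hydroxy-9βH-labda-8(17),14-dien-2α-yl (2Z)-2-methylbut-2-enoate
Product: 31 (13R)-3α,20-diacetoxy-7α,13-dihydroxy-9βH-labda-8(17),14-dien-2α-yl (2Z)-2-methylbut-2-enoate
Conditions: SeO2 (0.3 equiv), t-BuOOH, CH2Cl2, 0 → 25 °C
Reagents that add atoms: selenium dioxide (catalytic oxygen carrier), O=[Se]=O; tert-butyl hydroperoxide, CC(C)(C)OO
Why: Selenium dioxide allylic oxidation (ene reaction at C17 with removal of the axial 7α-hydrogen, then [2,3]-sigmatropic shift) returns oxygen to the α face of C7 and regenerates the exocyclic olefin, giving the axial 7α-alcohol.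

**Compound list**
1 | (3-bromopropoxy)(tert-butyl)dimethylsilane | BrCCCO[Si](C)(C)C(C)(C)C | starting material
2 | propyne | CC#C | starting material
3 | but-3-en-2-one (methyl vinyl ketone) | CC(=O)C=C | starting material
4 | [3-(tert-butyldimethylsilyloxy)propyl]magnesium bromide | Br[Mg]CCCO[Si](C)(C)C(C)(C)C | intermediate
5 | (Z)-[5-(tert-butyldimethylsilyloxy)-2-methylpent-1-en-1-yl]copper | [Cu]/C=C(C)\CCCO[Si](C)(C)C(C)(C)C | intermediate
6 | (5Z)-9-(tert-butyldimethylsilyloxy)-6-methyl-2-(trimethylsilyloxy)nona-2,5-diene | CC(O[Si](C)(C)C)=CC/C=C(C)\CCCO[Si](C)(C)C(C)(C)C | intermediate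
7 | (5Z)-9-(tert-butyldimethylsilyloxy)-6-methylnon-5-en-2-one | CC(=O)CC/C=C(C)\CCCO[Si](C)(C)C(C)(C)C | intermediate
8 | tert-butyldimethyl{[(4Z)-4-methyl-7-[(2R)-2-methyloxiran-2-yl]hept-4-en-1-yl]oxy}silane | C1O[C@]1(C)CC/C=C(C)\CCCO[Si](C)(C)C(C)(C)C | intermediate
9 | (3R,6Z)-10-(tert-butyldimethylsilyloxy)-3,7-dimethyldeca-1,6-dien-3-ol | C=C[C@](C)(O)CC/C=C(C)\CCCO[Si](C)(C)C(C)(C)C | intermediate
10 | (3R,6Z)-3,7-dimethyldeca-1,6-diene-3,10-diol | C=C[C@](C)(O)CC/C=C(C)\CCCO | intermediate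
11 | (3R,6Z)-10-iodo-3,7-dimethyldeca-1,6-dien-3-ol | C=C[C@](C)(O)CC/C=C(C)\CCCI | intermediate
12 | [(4Z,8R)-8-hydroxy-4,8-dimethyldeca-4,9-dien-1-yl]triphenylphosphonium iodide | C=C[C@](C)(O)CC/C=C(C)\CCC[P+](c1ccccc1)(c1ccccc1)c1ccccc1.[I-] | intermediate
13 | 1-(tert-butyldimethylsilyloxy)propan-2-one | CC(=O)CO[Si](C)(C)C(C)(C)C | starting material
14 | 3-methylbut-2-enal | CC(C)=CC=O | starting material
15 | 3-(tert-butyldimethylsilyloxy)prop-1-en-2-yl bis(isopinocampheyl)borinate | C=C(CO[Si](C)(C)C(C)(C)C)OB([C@@H]1C[C@@H]2C[C@H]([C@H]1C)C2(C)C)[C@@H]1C[C@@H]2C[C@H]([C@H]1C)C2(C)C | intermediate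
16 | bis(isopinocampheyl)boron aldolate of 17 (O-boryl at C2) | CC(C)=C[C@H](OB([C@@H]1C[C@@H]2C[C@H]([C@H]1C)C2(C)C)[C@@H]1C[C@@H]2C[C@H]([C@H]1C)C2(C)C)CC(=O)CO[Si](C)(C)C(C)(C)C | intermediate
17 | (4R)-1-(tert-butyldimethylsilyloxy)-4-hydroxy-6-methylhept-5-en-2-one | CC(C)=C[C@H](O)CC(=O)CO[Si](C)(C)C(C)(C)C | intermediate
18 | (4R)-1-(tert-butyldimethylsilyloxy)-4-[(2S)-3,3-dimethyloxiran-2-yl]-4-hydroxybutan-2-one | CC(C)(C)[Si](C)(C)OCC(=O)C[C@@H](O)[C@@H]1OC1(C)C | intermediate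
19 | (4R)-1-(tert-butyldimethylsilyloxy)-4-[(2S)-3,3-dimethyloxiran-2-yl]-4-(triethylsilyloxy)butan-2-one | CC(C)(C)[Si](C)(C)OCC(=O)C[C@@H](O[Si](CC)(CC)CC)[C@@H]1OC1(C)C | intermediate
20 | potassium alkoxide of the ylide [(4Z,8R)-8-hydroxy-4,8-dimethyldeca-4,9-dien-1-ylidene]triphenylphosphorane | C=C[C@](C)([O-])CC/C=C(C)\CCC=P(c1ccccc1)(c1ccccc1)c1ccccc1.[K+] | intermediate
21 | (2Z,6Z,10R)-1-(tert-butyldimethylsilyloxy)-2-{(2R)-2-[(2S)-3,3-dimethyloxiran-2-yl]-2-(triethylsilyloxy)ethyl}-6,10-dimethyldodeca-2,6,11-trien-10-ol | C=C[C@](C)(O)CC/C=C(C)\CC/C=C(\CO[Si](C)(C)C(C)(C)C)C[C@@H](O[Si](CC)(CC)CC)[C@@H]1OC1(C)C | intermediate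
22 | (2Z,6Z,10R)-2-{(2R)-2-[(2S)-3,3-dimethyloxiran-2-yl]-2-hydroxyethyl}-6,10-dimethyldodeca-2,6,11-triene-1,10-diol | C=C[C@](C)(O)CC/C=C(C)\CC/C=C(\CO)C[C@@H](O)[C@@H]1OC1(C)C | intermediate
23 | (2Z,6Z,10R)-2-{(2R)-2-[(2S)-3,3-dimethyloxiran-2-yl]-2-hydroxyethyl}-10-hydroxy-6,10-dimethyldodeca-2,6,11-trien-1-yl acetate | C=C[C@](C)(O)CC/C=C(C)\CC/C=C(\COC(C)=O)C[C@@H](O)[C@@H]1OC1(C)C | intermediate
24 | (2Z)-2-methylbut-2-enoic acid (angelic acid) | C/C=C(/C)C(=O)O | starting material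
25 | (2Z)-2-methylbut-2-enoic 2,4,6-trichlorobenzoic anhydride | C/C=C(/C)C(=O)OC(=O)c1c(Cl)cc(Cl)cc1Cl | intermediate
26 | (2Z,6Z,10R)-2-{(2R)-2-[(2S)-3,3-dimethyloxiran-2-yl]-2-[(2Z)-2-methylbut-2-enoyloxy]ethyl}-10-hydroxy-6,10-dimethyldodeca-2,6,11-trien-1-yl acetate | C=C[C@](C)(O)CC/C=C(C)\CC/C=C(\COC(C)=O)C[C@@H](OC(=O)/C(C)=C\C)[C@@H]1OC1(C)C | intermediate
27 | (13R)-20-acetoxy-3β,13-dihydroxy-9βH-labda-8(17),14-dien-2α-yl (2Z)-2-methylbut-2-enoate (H-5 α, C20 β, side chain 9α) | C=C[C@](C)(O)CC[C@@H]1C(=C)CC[C@H]2C(C)(C)[C@@H](O)[C@H](OC(=O)/C(C)=C\C)C[C@]12COC(C)=O | intermediate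
28 | (13R)-20-acetoxy-13-hydroxy-3-oxo-9βH-labda-8(17),14-dien-2α-yl (2Z)-2-methylbut-2-enoate | C=C[C@](C)(O)CC[C@@H]1C(=C)CC[C@H]2C(C)(C)C(=O)[C@H](OC(=O)/C(C)=C\C)C[C@]12COC(C)=O | intermediate
29 | lithium 3α-alkoxide from reduction of 28 | C=C[C@](C)(O)CC[C@@H]1C(=C)CC[C@H]2C(C)(C)[C@H]([O-])[C@H](OC(=O)/C(C)=C\C)C[C@]12COC(C)=O.[Li+] | intermediate
30 | (13R)-3α,20-diacetoxy-13-hydroxy-9βH-labda-8(17),14-dien-2α-yl (2Z)-2-methylbut-2-enoate | C=C[C@](C)(O)CC[C@@H]1C(=C)CC[C@H]2C(C)(C)[C@H](OC(C)=O)[C@H](OC(=O)/C(C)=C\C)C[C@]12COC(C)=O | intermediate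
31 | (13R)-3α,20-diacetoxy-7α,13-dihydroxy-9βH-labda-8(17),14-dien-2α-yl (2Z)-2-methylbut-2-enoate (CNP0147212.1) | C=C[C@](C)(O)CC[C@@H]1C(=C)[C@H](O)C[C@H]2C(C)(C)[C@H](OC(C)=O)[C@H](OC(=O)/C(C)=C\C)C[C@]12COC(C)=O | target

**Total step count:** 15.
**Longest linear sequence:** 12 (steps 1–4, then 8–15).

**Steps most likely to fail, with fallbacks**

- **Step 12, the radical bicyclization.** The C2 ester sits next to the epoxide and may disturb the chair preference, accept the C4 radical, or migrate onto the titanium alkoxide. The axial placement of C11 at the Z-olefin may also leak through a boat. The fallback sets out from 23 and comes back at 27. The free hydroxy epoxide 23 is cyclised with Cp2TiCl (Cp2TiCl2, Mn, THF) before any ester is on C2, giving the diol (13R)-2α,3β,13-trihydroxy-9βH-labda-8(17),14-dien-20-yl acetate F1. The equatorial 2α-hydroxyl of F1 is then acylated selectively over the neopentyl 3β-hydroxyl with mixed anhydride 25, which gives 27.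

- **Step 14, the C3 inversion.** The hydride may attack the wrong face, reduce the angelate in a conjugate sense, or the alkoxide may trigger 2→3 acyl migration. The fallback sets out from 28 and comes back at 30. Ketone 28 is reduced under catalyst control with a 3α-selective ketoreductase (NADPH, glucose/glucose dehydrogenase recycling, pH 7 buffer with cosolvent) to the isolated alcohol (13R)-20-acetoxy-3α,13-dihydroxy-9βH-labda-8(17),14-dien-2α-yl (2Z)-2-methylbut-2-enoate F2. F2 is acetylated separately (Ac2O, DMAP, pyridine) to 30.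

- **Step 15, the allylic hydroxylation.** The axial 9α chain may divert oxygen to the β face. The fallback sets out from 30 and comes back at 31. Oxidation of 30 with stoichiometric SeO2 gives 31 mixed with its epimer (13R)-3α,20-diacetoxy-7β,13-dihydroxy-9βH-labda-8(17),14-dien-2α-yl (2Z)-2-methylbut-2-enoate F3. The mixture is oxidised with MnO2 to the enone (13R)-3α,20-diacetoxy-13-hydroxy-7-oxo-9βH-labda-8(17),14-dien-2α-yl (2Z)-2-methylbut-2-enoate F4. 1,2-Reduction of F4 with NaBH4 and CeCl3·7H2O at −78 °C then delivers hydride from the β face, because the axial 9α chain blocks the α face, and gives 31.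

**Further compounds**
F1 | step 12 | (13R)-2α,3β,13-trihydroxy-9βH-labda-8(17),14-dien-20-yl acetate | C=C[C@](C)(O)CC[C@@H]1C(=C)CC[C@H]2C(C)(C)[C@@H](O)[C@H](O)C[C@]12COC(C)=O
F2 | step 14 | (13R)-20-acetoxy-3α,13-dihydroxy-9βH-labda-8(17),14-dien-2α-yl (2Z)-2-methylbut-2-enoate | C=C[C@](C)(O)CC[C@@H]1C(=C)CC[C@H]2C(C)(C)[C@H](O)[C@H](OC(=O)/C(C)=C\C)C[C@]12COC(C)=O
F3 | step 15 | (13R)-3α,20-diacetoxy-7β,13-dihydroxy-9βH-labda-8(17),14-dien-2α-yl (2Z)-2-methylbut-2-enoate | C=C[C@](C)(O)CC[C@@H]1C(=C)[C@@H](O)C[C@H]2C(C)(C)[C@H](OC(C)=O)[C@H](OC(=O)/C(C)=C\C)C[C@]12COC(C)=O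
F4 | step 15 | (13R)-3α,20-diacetoxy-13-hydroxy-7-oxo-9βH-labda-8(17),14-dien-2α-yl (2Z)-2-methylbut-2-enoate | C=C[C@](C)(O)CC[C@@H]1C(=C)C(=O)C[C@H]2C(C)(C)[C@H](OC(C)=O)[C@H](OC(=O)/C(C)=C\C)C[C@]12COC(C)=O
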